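**Plan**

- **Retrosynthesis (ent-labdane numbering).** The coumarate is cut at its C=C and at the C19–O acyl bond. Next come the diene at C13–C14, the C4–CH3 bond and a helper ketone at C3. Then C9–C10 is cut while a C4–C10 bond is drawn in. Last come the cyclopropane bonds C4–C5 and C4–C10 (diazo carbon), then C3–C4, C1–C2 and C6–C7.
- **Enabling feature.** In ring A, C4 bears C19 (which can be an ester) and sits next to C3 (which can be a ketone). C10 is fully substituted and carries CH3. The two are 1,3-related through C5, so ring A can be stored as the five-membered ring C4–C3–C2–C1–C10 fused to the cyclopropane C4–C5–C10. Heterolysis of the shared C4–C10 bond puts both charges where the structure stabilises them. The C8(17) methylene beside C9 is the footprint of an allylsilane that can attack C10.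
- **Forward order.** The open chain is built by a Grignard addition, two Johnson–Claisen rearrangements and a Claisen condensation. Diazo transfer and cyclopropanation then give the five-membered ring plus cyclopropane. One step expands this to ring A and closes ring B. C4 methylation, C3 deoxygenation, the side-chain diene, the C19 alcohol and the coumarate follow.
- **Stereochemistry.** The absolute sense comes from the ligand-controlled cyclopropanation (C4, C5, C10 of 11). The olefin geometries from chair Claisen transition states are translated in the key step into C10 (inversion), the trans ring fusion and C9 (chair). C4 is set by methylation anti to the C10 methyl. The coumarate E geometry comes from the decarboxylative condensation.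

Key step: step 8

Assumption: the (S,S)-bis(oxazoline) is taken to deliver (1S,5S,6S)-11. If the sense of induction is the opposite, the equally available (R,R)-ligand is used.
Remark: atoms are numbered as in ent-labdane (C1–C20) in all intermediates.

Step 1
Reactants: 1 pent-4-enal; 2 (2-bromoprop-2-en-1-yl)trimethylsilane
Product: 4 (±)-2-[(trimethylsilyl)methyl]hepta-1,6-dien-3-ol, via Grignard reagent 3 (not isolated)
Conditions: 2, Mg turnings, THF, 40 °C; then 1, −78 → 0 °C; aq. NH4Cl
Reagents that add atoms: none
Why: Grignard addition of the 1-(silylmethyl)vinyl nucleophile to an unhindered aldehyde joins C8 to C9; the carbinol centre is racemic and is erased in step 2.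

Step 2
Reactants: 4 silylmethyl dienol
Product: 5 methyl (4Z)-4-[(trimethylsilyl)methyl]nona-4,8-dienoate
Conditions: MeC(OMe)3 (6 equiv), EtCO2H (5 mol %), 110–125 °C, MeOH distilled off
Reagents that add atoms: trimethyl orthoacetate, CC(OC)(OC)OC
Why: The Johnson–Claisen rearrangement forms C6–C7 through a chair with the butenyl chain equatorial, which places C7 trans to C11 on C8=C9 (Z by the sequence rule because of silicon); the weak carboxylic acid should not protodesilylate the allylsilane.

Step 3
Reactants: 5 dienoate
Product: 7 (±)-(6Z)-2-methyl-6-[(trimethylsilyl)methyl]undeca-1,6,10-trien-3-ol, via dienal 6 (not isolated)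
Conditions: iBu2AlH (1.05 equiv), CH2Cl2, −78 °C; then isopropenylmagnesium bromide (1.5 equiv, THF), −78 → 0 °C; aq. potassium sodium tartrate
Reagents that add atoms: isopropenylmagnesium bromide, C=C(C)[Mg]Br
Why: Partial hydride reduction of a methyl ester to the aldehyde level followed by in situ Grignard addition is a standard one-pot homologation that joins C5 to C10; the new carbinol centre is racemic and is erased in step 4.

Step 4
Reactants: 7 trienol
Product: 8 methyl (4E,8Z)-4-methyl-8-[(trimethylsilyl)methyl]trideca-4,8,12-trienoate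
Conditions: MeC(OMe)3 (6 equiv), EtCO2H (5 mol %), 110–125 °C, MeOH distilled off
Reagents that add atoms: trimethyl orthoacetate, CC(OC)(OC)OC
Why: A second Johnson–Claisen rearrangement forms C1–C2 and gives the E-configured C10=C5 olefin through the chair with the long chain equatorial.

Step 5
Reactants: 8 trienoate
Product: 9 methyl (6E,10Z)-6-methyl-3-oxo-10-[(trimethylsilyl)methyl]pentadeca-6,10,14-trienoate
Conditions: methyl acetate (4 equiv), LiN(iPr)2 (4 equiv), THF, −78 °C; then 8, −78 → −10 °C; aq. NH4Cl
Reagents that add atoms: methyl acetate, COC(C)=O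
Why: The crossed Claisen condensation of an unhindered methyl ester with excess lithio methyl acetate forms C3–C4 and is driven by deprotonation of the β-keto ester; methoxide as leaving group avoids ester scrambling.

Step 6
Reactants: 9 β-keto ester
Product: 10 methyl (6E,10Z)-2-diazo-6-methyl-3-oxo-10-[(trimethylsilyl)methyl]pentadeca-6,10,14-trienoate
Conditions: 4-acetamidobenzenesulfonyl azide (1.2 equiv), Et3N, MeCN, 0 °C → rt
Reagents that add atoms: 4-acetamidobenzenesulfonyl azide, CC(=O)Nc1ccc(cc1)S(=O)(=O)N=[N+]=[N-]
Why: Regitz diazo transfer to an active methylene proceeds under mild amine base that leaves the olefins and the allylsilane untouched.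

Step 7
Reactants: 10 diazo keto ester
Product: 11 methyl (1S,5S,6S)-5-methyl-2-oxo-6-{(3Z)-3-[(trimethylsilyl)methyl]octa-3,7-dien-1-yl}bicyclo[3.1.0]hexane-1-carboxylate
Conditions: [Cu(MeCN)4]PF6 (5 mol %), 2,2′-isopropylidenebis[(4S)-4-tert-butyl-2-oxazoline] (6 mol %), toluene, 50 °C, slow addition of 10 (final 0.01 M)
Reagents that add atoms: none
Why: This is a catalytic asymmetric intramolecular cyclopropanation of a 2-diazo-3-oxohept-6-enoate by a monovalent copper bis(oxazoline) carbenoid, in which only C10=C5 is reachable through a five-membered ring, the syn addition turns the E-olefin into the exo C6 chain (cis to the C10 methyl), and the ligand selects the olefin face and so fixes C4, C5 and C10.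

Step 8
Reactants: 11 bicyclo[3.1.0]hexanone ester
Product: 13 methyl (1R,4aR,5R,8aR)-5-(but-3-en-1-yl)-4a-methyl-6-methylidene-2-oxodecahydronaphthalene-1-carboxylate, via silyl enol ether 12 (not isolated)
Conditions: Me3SiOTf (20 mol %), 2,6-di-tert-butyl-4-methylpyridine (30 mol %), CH2Cl2 (0.01 M), −78 → −30 °C; then 1 M HCl, THF, 0 °C
Reagents that add atoms: none
Why: Silylation of the β-keto ester carbonyl by Me3SiOTf polarises the cyclopropane, the shared C4–C10 bond breaks heterolytically (enol silane at C3/C4, developing tertiary cation at C10) while C9 of the allylsilane bonds to C10 from the rear, and the β-silyl cation at C8 gives up Me3Si+ to triflate, which regenerates the catalyst and leaves the C8(17) methylene; acid work-up hydrolyses 12 to 13. The closest known reaction types are the olefin-participated acid-catalysed opening of acylcyclopropanes (5-methyl-6-alkenylbicyclo[3.1.0]hexan-2-ones) and the allylsilane-terminated cation–olefin cyclisation. Ring A is not closed but grows from five to six members because C5 enters the ring when C4–C10 breaks, and ring B closes through a six-membered chair, endo to the C8=C9 bond and endo to the C5–C10 edge of the cyclopropane, as in epoxide-initiated polyene cyclisation. C10 is set by inversion (rear-side attack), which together with the retained C5 and the exo C6 chain inherited from the E-olefin gives the trans ring fusion; C9 is set by the chair with C11 equatorial as dictated by the C8=C9 geometry; C4 stays enolisable and is fixed in step 9. The step needs cleavage of the inner C4–C10 bond instead of the outer C4–C5 bond, and C–C bonding before proton loss: C10 is tertiary and C5 secondary, the freely rotating ester overlaps with either bond, attack at C5 would need a five-membered closure at a secondary centre, and the trisubstituted allylsilane is by far the best nucleophile present (the terminal vinyl group is inert). The hindered pyridine removes adventitious acid so that protodesilylation is held back.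

Step 9
Reactants: 13 bicyclic β-keto ester
Product: 14 methyl (1S,4aS,5R,8aS)-5-(but-3-en-1-yl)-1,4a-dimethyl-6-methylidene-2-oxodecahydronaphthalene-1-carboxylate
Conditions: K2CO3 (3 equiv), MeI (5 equiv), acetone, reflux
Reagents that add atoms: iodomethane, CI
Why: In this C-alkylation of a cyclic β-keto ester enolate, iodomethane approaches the planar enolate from the face opposite to the axial C10 methyl, so the new CH3 becomes equatorial and CO2Me axial (cis to the C10 methyl), the classical outcome for such A rings.

Step 10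
Reactants: 14 methylated keto ester
Product: 15 methyl (1S,2R,4aS,5R,8aS)-5-(but-3-en-1-yl)-2-hydroxy-1,4a-dimethyl-6-methylidene-decahydronaphthalene-1-carboxylate
Conditions: NaBH4, MeOH/CH2Cl2, −10 °C
Reagents that add atoms: none
Why: Borohydride reduces the ketone chemoselectively with axial hydride delivery from the face opposite to the axial C10 methyl and C4 ester, giving the equatorial alcohol, whose configuration is of no consequence because C3 becomes CH2.

Step 11
Reactants: 15 hydroxy ester
Product: 16 O-(C3) imidazole-1-carbothioate of 15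
Conditions: 1,1′-thiocarbonyldiimidazole (2 equiv), DMAP (0.2 equiv), 1,2-dichloroethane, 80 °C
Reagents that add atoms: 1,1′-thiocarbonyldiimidazole, S=C(n1ccnc1)n1ccnc1
Why: Neutral thioacylation of a hindered equatorial secondary alcohol avoids a free alkoxide and hence retro-aldol cleavage of the β-hydroxy ester.

Step 12
Reactants: 16 thiocarbonyl derivative
Product: 17 methyl (1R,4aS,5R,8aS)-5-(but-3-en-1-yl)-1,4a-dimethyl-6-methylidene-decahydronaphthalene-1-carboxylate
Conditions: Bu3SnH (1.5 equiv), AIBN (0.1 equiv), toluene, 100 °C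
Reagents that add atoms: none
Why: The Barton–McCombie deoxygenation removes the helper oxygen through a secondary C3 radical that has no olefin within cyclisation reach, and unactivated olefins are not hydrostannylated under these conditions.

Step 13
Reactants: 17 butenyl ester
Product: 18 methyl (1R,4aS,5R,8aS)-1,4a-dimethyl-6-methylidene-5-(3-oxobutyl)decahydronaphthalene-1-carboxylate
Conditions: PdCl2 (10 mol %), CuCl (1 equiv), O2 (1 atm), DMF/H2O 7:1, rt
Reagents that add atoms: water, O
Why: The Tsuji–Wacker oxidation by divalent palladium converts the monosubstituted terminal olefin into the methyl ketone (C13=O, C16H3), while the hindered 1,1-disubstituted C8(17) methylene reacts far more slowly.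

Step 14
Reactants: 18 methyl ketone
Product: 19 methyl (1R,4aS,5R,8aS)-1,4a-dimethyl-6-methylidene-5-{3-[(trifluoromethanesulfonyl)oxy]but-3-en-1-yl}decahydronaphthalene-1-carboxylate
Conditions: LiN(iPr)2 (1.1 equiv), THF, −78 °C; PhNTf2 (1.2 equiv), −78 → 0 °C
Reagents that add atoms: N-phenylbis(trifluoromethanesulfonimide), O=S(=O)(N(c1ccccc1)S(=O)(=O)C(F)(F)F)C(F)(F)F
Why: Kinetic deprotonation of a methyl ketone at the CH3 group and O-triflation of the terminal enolate give the 2-triflyloxy-1-alkene; the C19 ester has no α-hydrogen and is shielded.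

Step 15
Reactants: 19 enol triflate
Product: 20 methyl ent-labda-8(17),13(16),14-trien-19-oate
Conditions: Pd(PPh3)4 (5 mol %), LiCl (3 equiv), tributyl(vinyl)stannane (1.2 equiv), THF, 65 °C
Reagents that add atoms: tributyl(vinyl)stannane, C=C[Sn](CCCC)(CCCC)CCCC
Why: The Stille coupling of an enol triflate with a vinylstannane at zerovalent palladium forms C13–C14 and delivers the 2-substituted buta-1,3-diene without positional ambiguity.

Step 16
Reactants: 20 triene ester
Product: 21 ent-labda-8(17),13(16),14-trien-19-ol
Conditions: LiAlH4 (2 equiv), Et2O, reflux; aq. NaOH work-up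
Reagents that add atoms: none
Why: LiAlH4 reduces the hindered axial ester to the neopentyl primary alcohol and leaves the unactivated olefins and the diene untouched.

Step 17
Reactants: 21 trienol; 22 Meldrum's acid (2,2-dimethyl-1,3-dioxane-4,6-dione)
Product: 23 hydrogen malonate of 21 (C19–O–CO–CH2–CO2H)
Conditions: toluene, BHT (trace), 105 °C
Reagents that add atoms: none
Why: Thermal alcoholysis of Meldrum's acid with loss of acetone acylates even hindered alcohols and gives the malonic half-ester without coupling reagents or protecting groups.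

Step 18
Reactants: 23 malonic half-ester; 24 4-hydroxybenzaldehyde
Product: 25 [(1R,4aS,5R,8aS)-1,4a-dimethyl-6-methylidene-5-(3-methylidenepent-4-en-1-yl)decahydronaphthalen-1-yl]methyl (2E)-3-(4-hydroxyphenyl)prop-2-enoate (target)
Conditions: pyridine, piperidine (10 mol %), 60 °C
Reagents that add atoms: none
Why: The Knoevenagel–Doebner condensation of a malonic half-ester with the free hydroxybenzaldehyde, followed by decarboxylation, gives the E-cinnamate directly, so the phenol needs no protection.

**Compound list**

1 | pent-4-enal | C=CCCC=O | starting material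
2 | (2-bromoprop-2-en-1-yl)trimethylsilane | C=C(Br)C[Si](C)(C)C | starting material
3 | [3-(trimethylsilyl)prop-1-en-2-yl]magnesium bromide | C=C([Mg]Br)C[Si](C)(C)C | intermediate
4 | (±)-2-[(trimethylsilyl)methyl]hepta-1,6-dien-3-ol | C=CCCC(O)C(=C)C[Si](C)(C)C | intermediate
5 | methyl (4Z)-4-[(trimethylsilyl)methyl]nona-4,8-dienoate | COC(=O)CC/C(C[Si](C)(C)C)=C/CCC=C | intermediate
6 | (4Z)-4-[(trimethylsilyl)methyl]nona-4,8-dienal | O=CCC/C(C[Si](C)(C)C)=C/CCC=C | intermediate
7 | (±)-(6Z)-2-methyl-6-[(trimethylsilyl)methyl]undeca-1,6,10-trien-3-ol | C=C(C)C(O)CC/C(C[Si](C)(C)C)=C/CCC=C | intermediate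
8 | methyl (4E,8Z)-4-methyl-8-[(trimethylsilyl)methyl]trideca-4,8,12-trienoate | COC(=O)CC/C(C)=C/CC/C(C[Si](C)(C)C)=C/CCC=C | intermediate
9 | methyl (6E,10Z)-6-methyl-3-oxo-10-[(trimethylsilyl)methyl]pentadeca-6,10,14-trienoate | COC(=O)CC(=O)CC/C(C)=C/CC/C(C[Si](C)(C)C)=C/CCC=C | intermediate
10 | methyl (6E,10Z)-2-diazo-6-methyl-3-oxo-10-[(trimethylsilyl)methyl]pentadeca-6,10,14-trienoate | COC(=O)C(=[N+]=[N-])C(=O)CC/C(C)=C/CC/C(C[Si](C)(C)C)=C/CCC=C | intermediate
11 | methyl (1S,5S,6S)-5-methyl-2-oxo-6-{(3Z)-3-[(trimethylsilyl)methyl]octa-3,7-dien-1-yl}bicyclo[3.1.0]hexane-1-carboxylate (chain exo, cis to the ring methyl and the ester) | COC(=O)[C@]12C(=O)CC[C@@]1(C)[C@@H]2CC/C(C[Si](C)(C)C)=C/CCC=C | intermediate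
12 | methyl (4aS,5R,8aS)-5-(but-3-en-1-yl)-4a-methyl-6-methylidene-2-[(trimethylsilyl)oxy]-3,4,4a,5,6,7,8,8a-octahydronaphthalene-1-carboxylate | C=CCC[C@@H]1C(=C)CC[C@@H]2C(C(=O)OC)=C(O[Si](C)(C)C)CC[C@@]12C | intermediate
13 | methyl (1R,4aR,5R,8aR)-5-(but-3-en-1-yl)-4a-methyl-6-methylidene-2-oxodecahydronaphthalene-1-carboxylate (trans-decalin; C4 enolisable, drawn with equatorial ester) | C=CCC[C@@H]1C(=C)CC[C@@H]2[C@@H](C(=O)OC)C(=O)CC[C@@]12C | intermediate
14 | methyl (1S,4aS,5R,8aS)-5-(but-3-en-1-yl)-1,4a-dimethyl-6-methylidene-2-oxodecahydronaphthalene-1-carboxylate (ester axial, cis to the C10 methyl) | C=CCC[C@@H]1C(=C)CC[C@@H]2[C@](C)(C(=O)OC)C(=O)CC[C@@]12C | intermediate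
15 | methyl (1S,2R,4aS,5R,8aS)-5-(but-3-en-1-yl)-2-hydroxy-1,4a-dimethyl-6-methylidene-decahydronaphthalene-1-carboxylate | C=CCC[C@@H]1C(=C)CC[C@@H]2[C@](C)(C(=O)OC)[C@H](O)CC[C@@]12C | intermediate
16 | methyl (1S,2R,4aS,5R,8aS)-5-(but-3-en-1-yl)-2-[(1H-imidazol-1-ylcarbonothioyl)oxy]-1,4a-dimethyl-6-methylidene-decahydronaphthalene-1-carboxylate | C=CCC[C@@H]1C(=C)CC[C@@H]2[C@](C)(C(=O)OC)[C@H](OC(=S)n3ccnc3)CC[C@@]12C | intermediate
17 | methyl (1R,4aS,5R,8aS)-5-(but-3-en-1-yl)-1,4a-dimethyl-6-methylidene-decahydronaphthalene-1-carboxylate | C=CCC[C@@H]1C(=C)CC[C@@H]2[C@](C)(C(=O)OC)CCC[C@@]12C | intermediate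
18 | methyl (1R,4aS,5R,8aS)-1,4a-dimethyl-6-methylidene-5-(3-oxobutyl)decahydronaphthalene-1-carboxylate | CC(=O)CC[C@@H]1C(=C)CC[C@@H]2[C@](C)(C(=O)OC)CCC[C@@]12C | intermediate
19 | methyl (1R,4aS,5R,8aS)-1,4a-dimethyl-6-methylidene-5-{3-[(trifluoromethanesulfonyl)oxy]but-3-en-1-yl}decahydronaphthalene-1-carboxylate | C=C(OS(=O)(=O)C(F)(F)F)CC[C@@H]1C(=C)CC[C@@H]2[C@](C)(C(=O)OC)CCC[C@@]12C | intermediate
20 | methyl ent-labda-8(17),13(16),14-trien-19-oate, (4R,5S,9R,10S) | C=CC(=C)CC[C@@H]1C(=C)CC[C@@H]2[C@](C)(C(=O)OC)CCC[C@@]12C | intermediate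
21 | ent-labda-8(17),13(16),14-trien-19-ol, (4R,5S,9R,10S) | C=CC(=C)CC[C@@H]1C(=C)CC[C@@H]2[C@](C)(CO)CCC[C@@]12C | intermediate
22 | Meldrum's acid (2,2-dimethyl-1,3-dioxane-4,6-dione) | CC1(C)OC(=O)CC(=O)O1 | starting material
23 | 3-oxo-3-{[ent-labda-8(17),13(16),14-trien-19-yl]oxy}propanoic acid | C=CC(=C)CC[C@@H]1C(=C)CC[C@@H]2[C@](C)(COC(=O)CC(=O)O)CCC[C@@]12C | intermediate
24 | 4-hydroxybenzaldehyde | O=Cc1ccc(O)cc1 | starting material
25 | ent-labda-8(17),13(16),14-trien-19-yl (E)-4-hydroxycinnamate, (4R,5S,9R,10S) | C=CC(=C)CC[C@@H]1C(=C)CC[C@@H]2[C@](C)(COC(=O)/C=C/c3ccc(O)cc3)CCC[C@@]12C | target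

Total step count: 18. Longest linear sequence: 18 steps (from 1 and 2 to 25).

**Steps most likely to fail**

1. **Step 8.**
   - The outer C4–C5 bond may break instead of the inner one. C10 may lose a proton before C9 has bonded. The allylsilane may be protodesilylated.
   - The fallback sets out from 11 and keeps the five-to-six expansion, but it changes the activation from an acceptor-polarised cyclopropane to a cyclopropylcarbinyl cation.
   - Luche reduction (NaBH4, CeCl3·7H2O, MeOH, −20 °C) should give the cyclopropyl carbinol F1.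
   - Ionisation of the C3 hydroxyl (Me3SiOTf 20 mol %, hindered pyridine, CH2Cl2, −78 → −20 °C) opens the ring in the Julia-type cyclopropylcarbinyl-to-homoallyl sense. C3=C4 forms as C4–C10 breaks towards tertiary C10, and the allylsilane closes ring B. This should give the conjugated ester F2.
   - Dissolving-metal reductive methylation (Li, NH3/THF, tBuOH 1 equiv, −78 °C; then MeI) alkylates the ester enolate from the equatorial face. The sequence comes back to the route at 17 and bypasses 13–16.

2. **Step 7.**
   - Facial discrimination by the catalyst may be insufficient, and carbene dimerisation may compete.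
   - The fallback sets out from 9 and replaces catalyst control by a covalently bound auxiliary with separation of diastereomers.
   - Transesterification through the acylketene ((−)-menthol, DMAP, toluene, reflux, MeOH removed) should give the menthyl β-keto ester F3.
   - Diazo transfer as in step 6 gives the diazo ester F4.
   - Cyclopropanation with achiral Cu(acac)2 (toluene, reflux) gives two diastereomers. The (1S,5S,6S)-cyclopropane F5 is separated from them by chromatography or crystallisation.
   - The conditions of step 8 give the bicyclic menthyl β-keto ester F6.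
   - Exchange with methanol (MeOH/toluene, DMAP, reflux) comes back to the route at 13.

3. **Step 14.**
   - Deprotonation may occur at C12 instead of C16. This would lead to an internal enol triflate and then to an isomeric diene that is hard to remove.
   - The fallback sets out from 17 and builds the diene by two olefinations. The four butenyl carbons then become C11–C14.
   - Hydroboration with 9-BBN (THF, 0 °C → rt; NaOH/H2O2) is selective for the monosubstituted olefin and should give the primary alcohol F7.
   - Dess–Martin oxidation gives the aldehyde F8.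
   - α-Methylenation (aq. formaldehyde, pyrrolidine and propionic acid as catalysts, iPrOH, 45 °C) gives the 2-substituted acrolein F9.
   - Wittig methylenation (Ph3P=CH2, THF, 0 °C) comes back to the route at 20.

**Further compounds**

F1 | step 8 | methyl (1S,5S,6S)-2-hydroxy-5-methyl-6-{(3Z)-3-[(trimethylsilyl)methyl]octa-3,7-dien-1-yl}bicyclo[3.1.0]hexane-1-carboxylate (C2 epimers) | COC(=O)[C@]12C(O)CC[C@@]1(C)[C@@H]2CC/C(C[Si](C)(C)C)=C/CCC=C
F2 | step 8 | methyl (4aS,5R,8aS)-5-(but-3-en-1-yl)-4a-methyl-6-methylidene-3,4,4a,5,6,7,8,8a-octahydronaphthalene-1-carboxylate | C=CCC[C@@H]1C(=C)CC[C@@H]2C(C(=O)OC)=CCC[C@@]12C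
F3 | step 7 | (1R,2S,5R)-menthyl (6E,10Z)-6-methyl-3-oxo-10-[(trimethylsilyl)methyl]pentadeca-6,10,14-trienoate | CC(C)[C@@H]1CC[C@@H](C)C[C@H]1OC(=O)CC(=O)CC/C(C)=C/CC/C(C[Si](C)(C)C)=C/CCC=C
F4 | step 7 | (1R,2S,5R)-menthyl (6E,10Z)-2-diazo-6-methyl-3-oxo-10-[(trimethylsilyl)methyl]pentadeca-6,10,14-trienoate | CC(C)[C@@H]1CC[C@@H](C)C[C@H]1OC(=O)C(=[N+]=[N-])C(=O)CC/C(C)=C/CC/C(C[Si](C)(C)C)=C/CCC=C
F5 | step 7 | (1R,2S,5R)-menthyl (1S,5S,6S)-5-methyl-2-oxo-6-{(3Z)-3-[(trimethylsilyl)methyl]octa-3,7-dien-1-yl}bicyclo[3.1.0]hexane-1-carboxylate | CC(C)[C@@H]1CC[C@@H](C)C[C@H]1OC(=O)[C@]23C(=O)CC[C@@]2(C)[C@@H]3CC/C(C[Si](C)(C)C)=C/CCC=C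
F6 | step 7 | (1R,2S,5R)-menthyl (1R,4aR,5R,8aR)-5-(but-3-en-1-yl)-4a-methyl-6-methylidene-2-oxodecahydronaphthalene-1-carboxylate | C=CCC[C@@H]1C(=C)CC[C@@H]2[C@@H](C(=O)O[C@@H]3C[C@H](C)CC[C@H]3C(C)C)C(=O)CC[C@@]12C
F7 | step 14 | methyl (1R,4aS,5R,8aS)-5-(4-hydroxybutyl)-1,4a-dimethyl-6-methylidene-decahydronaphthalene-1-carboxylate | OCCCC[C@@H]1C(=C)CC[C@@H]2[C@](C)(C(=O)OC)CCC[C@@]12C
F8 | step 14 | methyl (1R,4aS,5R,8aS)-1,4a-dimethyl-6-methylidene-5-(4-oxobutyl)decahydronaphthalene-1-carboxylate | O=CCCC[C@@H]1C(=C)CC[C@@H]2[C@](C)(C(=O)OC)CCC[C@@]12C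
F9 | step 14 | methyl (1R,4aS,5R,8aS)-5-(3-formylbut-3-en-1-yl)-1,4a-dimethyl-6-methylidene-decahydronaphthalene-1-carboxylate | O=CC(=C)CC[C@@H]1C(=C)CC[C@@H]2[C@](C)(C(=O)OC)CCC[C@@]12C
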